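The cyclohexene (C1 aroyl, C2 aryl, C3=C4 with methyl on C4, C5, C6 resorcinyl) is cut at C1–C6. The route uses the fact that C6 is benzylic and para to a phenolic oxygen of its resorcinol ring, and beta to the C1 ketone. Anodic oxidation of that one free phenol should give a para-quinone methide at C6, which the C1 enol captures, closing the ring and setting C1 and C6 against C2 in one operation. The precursor is an open-chain (Z)-alkenyl aryl ketone with the C2 stereocentre in place and a 4-hydroxyphenethyl terminus. All other phenols, including the resorcinol oxygen ortho to C6, are methoxymethyl (MOM) ethers; a bromine marks the later chalcone site.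

Key step: step 15

Assumption: (S,S)-Ph-bod* is taken to expose the Si face of the beta carbon of chalcone 7 to the alkenylrhodium species; if the induction proves opposite, the (R,R) ligand is used and nothing else changes.

Locants: ring atoms C1–C6 of the overview are locants 1–6 of the cyclohexenyl methanone names (23 onwards) and correspond to C2–C7 of the heptenone chain in 20–22.

Step 1
Reactants: 1 2,4-dihydroxyacetophenone
Product: 2 1-[2,4-dihydroxy-3-(3-methylbut-2-enyl)phenyl]ethanone
Conditions: prenyl bromide, DBU, THF, 0 °C to rt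
Reagents that add atoms: prenyl bromide, CC(C)=CCBr
Why: Phenoxide C-alkylation (C-prenylation) is expected to favour C3, the ring carbon activated by both oxygens, in a weakly polar solvent; O-prenyl and C5 isomers are removed by chromatography.

Step 2
Reactants: 2 3-prenyl-2,4-dihydroxyacetophenone
Product: 3 1-[2,4-bis(methoxymethoxy)-3-(3-methylbut-2-enyl)phenyl]ethanone
Conditions: NaH, MOMCl, DMF, 0 °C to rt
Reagents that add atoms: chloromethyl methyl ether, COCCl
Why: Williamson-type MOM ether formation; NaH is used because the 2-hydroxyl is chelated to the acetyl group and flanked by the prenyl chain.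

Step 3
Reactants: 4 2,6-dihydroxybenzaldehyde
Product: 5 2,6-bis(methoxymethoxy)benzaldehyde
Conditions: MOMCl, i-Pr2NEt, CH2Cl2, 0 °C to rt
Reagents that add atoms: chloromethyl methyl ether, COCCl
Why: MOM ether formation of both phenols under amine base leaves the aldehyde untouched.

Step 4
Reactants: 5 2,6-bis(methoxymethoxy)benzaldehyde
Product: 6 3-bromo-2,6-bis(methoxymethoxy)benzaldehyde
Conditions: NBS, MeCN, 0 °C to rt
Reagents that add atoms: N-bromosuccinimide, O=C1CCC(=O)N1Br
Why: Electrophilic aromatic bromination goes to C3 (equivalent to C5), ortho to one acetal ether and para to the other, and the first bromine deactivates the ring against a second substitution.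

Step 5
Reactants: 3 protected prenyl acetophenone; 6 bromo aldehyde
Product: 7 (E)-1-[2,4-bis(methoxymethoxy)-3-(3-methylbut-2-enyl)phenyl]-3-[3-bromo-2,6-bis(methoxymethoxy)phenyl]prop-2-en-1-one
Conditions: KOH, EtOH/H2O, rt
Reagents that add atoms: none
Why: Claisen–Schmidt condensation of the methyl ketone enolate with the non-enolisable aldehyde, followed by E1cB dehydration, gives the E-enone; MOM ethers, prenyl group and aryl bromide are inert to hydroxide.

Step 6
Reactants: 8 2,4-dihydroxybenzaldehyde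
Product: 9 2-hydroxy-4-(triisopropylsilyloxy)benzaldehyde
Conditions: TIPSCl (1 equiv), imidazole, CH2Cl2, 0 °C
Reagents that add atoms: chlorotriisopropylsilane, CC(C)[Si](Cl)(C(C)C)C(C)C
Why: Selective silylation occurs at the 4-hydroxyl, which is not hydrogen-bonded to the formyl group and is the more acidic and accessible one.

Step 7
Reactants: 9 4-silyloxy salicylaldehyde
Product: 10 2-(methoxymethoxy)-4-(triisopropylsilyloxy)benzaldehyde
Conditions: MOMCl, i-Pr2NEt, CH2Cl2, 0 °C to rt
Reagents that add atoms: chloromethyl methyl ether, COCCl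
Why: MOM ether formation of the remaining chelated phenol under amine base leaves the aryl silyl ether intact and differentiates the two resorcinol oxygens.

Step 8
Reactants: 10 differentiated aldehyde
Product: 11 [4-ethenyl-3-(methoxymethoxy)phenoxy]triisopropylsilane
Conditions: Ph3PCH3Br, KOt-Bu, THF, 0 °C to rt
Reagents that add atoms: methyltriphenylphosphonium bromide, C[P+](c1ccccc1)(c1ccccc1)c1ccccc1.[Br-]
Why: Wittig methylenation of the aldehyde with the unstabilised ylide.

Step 9
Reactants: 11 styrene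
Product: 13 2-[2-(methoxymethoxy)-4-(triisopropylsilyloxy)phenyl]ethan-1-ol, via B-alkyl-9-BBN adduct 12 (not isolated)
Conditions: 9-BBN, THF, 0 °C to rt; then H2O2, NaOAc (aq.), 0 °C to rt
Reagents that add atoms: hydrogen peroxide, OO
Why: Anti-Markovnikov hydroboration with the bulky dialkylborane puts boron on the terminal carbon, and buffered peroxide oxidation replaces it by hydroxyl without cleaving the aryl silyl ether.

Step 10
Reactants: 13 arylethanol
Product: 14 [4-(2-iodoethyl)-3-(methoxymethoxy)phenoxy]triisopropylsilane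
Conditions: I2, PPh3, imidazole, CH2Cl2, 0 °C to rt
Reagents that add atoms: iodine, II
Why: Appel-type iodination converts the primary alcohol by SN2 displacement of its alkoxyphosphonium salt.

Step 11
Reactants: 15 propyne
Product: 17 2-[(Z)-2-bromoprop-1-enyl]-4,4,5,5-tetramethyl-1,3,2-dioxaborolane, via (Z)-2-bromoprop-1-enyl(dibromo)borane 16 (not isolated)
Conditions: BBr3, CH2Cl2, −78 °C; then pinacol, −78 °C to rt
Reagents that add atoms: boron tribromide, BrB(Br)Br; pinacol, CC(C)(O)C(C)(C)O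
Why: syn-Bromoboration of the terminal alkyne places boron on the terminal carbon cis to bromine, and ligand exchange with pinacol fixes the (Z)-alkenylboronate.

Step 12
Reactants: 14 homobenzyl iodide; 17 (Z)-bromoalkenylboronate
Product: 19 2-[(Z)-4-[2-(methoxymethoxy)-4-(triisopropylsilyloxy)phenyl]-2-methylbut-1-enyl]-4,4,5,5-tetramethyl-1,3,2-dioxaborolane, via alkylzinc iodide 18 (not isolated)
Conditions: Zn dust, LiCl, THF, 40 °C; then 17, Pd(P(t-Bu)3)2 (2 mol %), THF, rt
Reagents that add atoms: none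
Why: Zinc insertion into the primary iodide followed by Negishi coupling at the C–Br bond proceeds with retention of alkene geometry, and the pinacol boronate does not transmetalate without base, so the homobenzyl chain ends up cis to boron.

Step 13
Reactants: 7 (E)-bromochalcone; 19 (Z)-alkenylboronate
Product: 20 (3R,4Z)-1-[2,4-bis(methoxymethoxy)-3-(3-methylbut-2-enyl)phenyl]-3-[3-bromo-2,6-bis(methoxymethoxy)phenyl]-7-[2-(methoxymethoxy)-4-(triisopropylsilyloxy)phenyl]-5-methylhept-4-en-1-one
Conditions: [RhCl(C2H4)2]2 (2.5 mol %), (1S,4S)-2,5-diphenylbicyclo[2.2.2]octa-2,5-diene [(S,S)-Ph-bod*] (5.5 mol %), KOH (aq., 50 mol %), 1,4-dioxane/H2O (10:1), 50 °C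
Reagents that add atoms: none
Why: Rhodium-catalysed asymmetric 1,4-addition (Hayashi–Miyaura type) transfers the alkenyl group from boron to rhodium with retention of the Z geometry and inserts the enone on the face left open by the C2-symmetric diene, which sets the (R) centre (ring C2); the labile ethylene ligands leave no achiral rhodium catalyst behind, and the aryl bromide is inert to monovalent rhodium.

Step 14
Reactants: 20 silyl-protected adduct
Product: 21 (3R,4Z)-1-[2,4-bis(methoxymethoxy)-3-(3-methylbut-2-enyl)phenyl]-3-[3-bromo-2,6-bis(methoxymethoxy)phenyl]-7-[4-hydroxy-2-(methoxymethoxy)phenyl]-5-methylhept-4-en-1-one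
Conditions: TBAF, AcOH (1:1), THF, 0 °C
Reagents that add atoms: none
Why: Fluoride-mediated cleavage of the aryl silyl ether frees only the para phenol, with acetic acid buffering the phenoxide; MOM ethers, ketone and aryl bromide are unaffected.

Step 15
Reactants: 21 open-chain para-phenol ketone
Product: 23 [2,4-bis(methoxymethoxy)-3-(3-methylbut-2-enyl)phenyl][(1S,2S,6R)-2-[3-bromo-2,6-bis(methoxymethoxy)phenyl]-6-[4-hydroxy-2-(methoxymethoxy)phenyl]-4-methylcyclohex-3-en-1-yl]methanone, via para-quinone methide 22 (not isolated)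
Conditions: undivided cell, graphite anode, Pt cathode, n-Bu4NPF6 (0.1 M), 2,6-lutidine (1 equiv), HFIP/CH2Cl2 (1:4), 5 mM, constant current 1 mA cm−2, 2.1 F mol−1, rt
Reagents that add atoms: none
Why: Proposed new method: the only free phenol of 21 is its most easily oxidised group, so loss of two electrons and two protons at the anode should give para-quinone methide 22 at C6, whose methide carbon (activated by hydrogen bonding to HFIP) is attacked by C1 of the ketone enol (keto–enol exchange mediated by the lutidine/lutidinium pair) with rearomatisation, so that C1–H and C6–H are coupled while hydrogen is released at the cathode. The closest known reactions are anodic oxidations of para-alkylphenols to quinone methides that are trapped by nucleophiles, and Michael additions of ketone enols to para-quinone methides. The cyclohexene closes in a 6-(enol-exo)-exo-trig mode, made possible by the (Z)-alkene that holds C2 and C5 on the same side; no other nucleophilic site can reach C6 through an unstrained ring, and both ortho carbons of the C2 aryl group are substituted. C6 is set by a chair-like transition state in which the C2 aryl group and the quinone methide ring are both pseudo-equatorial, which puts the two aryl groups cis; C1 is set trans to both in the same chair and, being alpha to the ketone, can later equilibrate to this all-equatorial arrangement. The step needs oxidation of one phenol in the presence of two trisubstituted alkenes, five aryl acetal ethers and an aryl bromide, which is secured by the lower oxidation potential of the free phenol, by limiting the charge to about two faradays per mole and by the buffered undivided cell; the MOM group on the ortho oxygen excludes an ortho-quinone methide and phenol-onto-alkene (chroman) closure at C4.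

Step 16
Reactants: 23 cyclohexene phenol
Product: 24 [(1S,2S,6R)-6-[2,4-bis(methoxymethoxy)phenyl]-2-[3-bromo-2,6-bis(methoxymethoxy)phenyl]-4-methylcyclohex-3-en-1-yl][2,4-bis(methoxymethoxy)-3-(3-methylbut-2-enyl)phenyl]methanone
Conditions: MOMCl, i-Pr2NEt, CH2Cl2, 0 °C to rt
Reagents that add atoms: chloromethyl methyl ether, COCCl
Why: MOM ether formation of the phenol blocks base-induced retro-Michael opening of the C1–C6 bond (phenoxide to quinone methide) before the basic steps that follow.

Step 17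
Reactants: 24 hexa-MOM aryl bromide
Product: 26 [(1S,2S,6R)-2-[3-acetyl-2,6-bis(methoxymethoxy)phenyl]-6-[2,4-bis(methoxymethoxy)phenyl]-4-methylcyclohex-3-en-1-yl][2,4-bis(methoxymethoxy)-3-(3-methylbut-2-enyl)phenyl]methanone, via 1-ethoxyvinyl arene 25 (not isolated)
Conditions: tributyl(1-ethoxyvinyl)stannane, Pd(PPh3)4 (5 mol %), toluene, 100 °C; then 1 M HCl, THF, 0 °C
Reagents that add atoms: tributyl(1-ethoxyvinyl)stannane, C=C(OCC)[Sn](CCCC)(CCCC)CCCC; water, O
Why: Stille coupling of the aryl bromide with the acetyl anion equivalent is followed by mild acid hydrolysis of the enol ether, which is far faster than cleavage of aryl MOM ethers.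

Step 18
Reactants: 8 2,4-dihydroxybenzaldehyde
Product: 27 2,4-bis(methoxymethoxy)benzaldehyde
Conditions: MOMCl, i-Pr2NEt, CH2Cl2, 0 °C to rt
Reagents that add atoms: chloromethyl methyl ether, COCCl
Why: MOM ether formation of both phenols under amine base.

Step 19
Reactants: 26 acetyl compound; 27 protected resorcinol aldehyde
Product: 28 (E)-1-[3-[(1S,5R,6S)-6-[2,4-bis(methoxymethoxy)-3-(3-methylbut-2-enyl)benzoyl]-5-[2,4-bis(methoxymethoxy)phenyl]-3-methylcyclohex-2-en-1-yl]-2,4-bis(methoxymethoxy)phenyl]-3-[2,4-bis(methoxymethoxy)phenyl]prop-2-en-1-one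
Conditions: KOH, EtOH/THF, rt
Reagents that add atoms: none
Why: Claisen–Schmidt condensation can occur only at the methyl ketone, because the C1 ketone has a tertiary alpha carbon; C1 may enolise under hydroxide, but the all-equatorial trans,trans arrangement is the thermodynamic one and should be retained.

Step 20
Reactants: 28 octa-MOM kuwanon I
Product: 29 kuwanon I, (E)-1-[3-[(1S,5R,6S)-6-[2,4-dihydroxy-3-(3-methylbut-2-enyl)benzoyl]-5-(2,4-dihydroxyphenyl)-3-methylcyclohex-2-en-1-yl]-2,4-dihydroxyphenyl]-3-(2,4-dihydroxyphenyl)prop-2-en-1-one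
Conditions: 3 M HCl (aq.), MeOH, rt to 40 °C
Reagents that add atoms: none
Why: Acid-catalysed acetal exchange with methanol frees all eight phenols as dimethoxymethane; the mild temperature is chosen so that the prenyl group and the 2'-hydroxychalcone do not cyclise.

Compound list
1 | 2,4-dihydroxyacetophenone | CC(=O)c1ccc(O)cc1O | starting material
2 | 1-[2,4-dihydroxy-3-(3-methylbut-2-enyl)phenyl]ethanone | CC(=O)c1ccc(O)c(CC=C(C)C)c1O | intermediate
3 | 1-[2,4-bis(methoxymethoxy)-3-(3-methylbut-2-enyl)phenyl]ethanone | CC(=O)c1ccc(OCOC)c(CC=C(C)C)c1OCOC | intermediate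
4 | 2,6-dihydroxybenzaldehyde | O=Cc1c(O)cccc1O | starting material
5 | 2,6-bis(methoxymethoxy)benzaldehyde | O=Cc1c(OCOC)cccc1OCOC | intermediate
6 | 3-bromo-2,6-bis(methoxymethoxy)benzaldehyde | O=Cc1c(OCOC)ccc(Br)c1OCOC | intermediate
7 | (E)-1-[2,4-bis(methoxymethoxy)-3-(3-methylbut-2-enyl)phenyl]-3-[3-bromo-2,6-bis(methoxymethoxy)phenyl]prop-2-en-1-one | O=C(/C=C/c1c(OCOC)ccc(Br)c1OCOC)c1ccc(OCOC)c(CC=C(C)C)c1OCOC | intermediate
8 | 2,4-dihydroxybenzaldehyde | O=Cc1ccc(O)cc1O | starting material
9 | 2-hydroxy-4-(triisopropylsilyloxy)benzaldehyde | O=Cc1ccc(O[Si](C(C)C)(C(C)C)C(C)C)cc1O | intermediate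
10 | 2-(methoxymethoxy)-4-(triisopropylsilyloxy)benzaldehyde | O=Cc1ccc(O[Si](C(C)C)(C(C)C)C(C)C)cc1OCOC | intermediate
11 | [4-ethenyl-3-(methoxymethoxy)phenoxy]triisopropylsilane | C=Cc1ccc(O[Si](C(C)C)(C(C)C)C(C)C)cc1OCOC | intermediate
12 | 9-[2-[2-(methoxymethoxy)-4-(triisopropylsilyloxy)phenyl]ethyl]-9-borabicyclo[3.3.1]nonane | COCOc1cc(O[Si](C(C)C)(C(C)C)C(C)C)ccc1CCB1C2CCCC1CCC2 | intermediate (not isolated)
13 | 2-[2-(methoxymethoxy)-4-(triisopropylsilyloxy)phenyl]ethan-1-ol | OCCc1ccc(O[Si](C(C)C)(C(C)C)C(C)C)cc1OCOC | intermediate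
14 | [4-(2-iodoethyl)-3-(methoxymethoxy)phenoxy]triisopropylsilane | ICCc1ccc(O[Si](C(C)C)(C(C)C)C(C)C)cc1OCOC | intermediate
15 | propyne | CC#C | starting material
16 | dibromo[(Z)-2-bromoprop-1-enyl]borane | C/C(Br)=C/B(Br)Br | intermediate (not isolated)
17 | 2-[(Z)-2-bromoprop-1-enyl]-4,4,5,5-tetramethyl-1,3,2-dioxaborolane | C/C(Br)=C/B1OC(C)(C)C(C)(C)O1 | intermediate
18 | [2-[2-(methoxymethoxy)-4-(triisopropylsilyloxy)phenyl]ethyl]zinc iodide | I[Zn]CCc1ccc(O[Si](C(C)C)(C(C)C)C(C)C)cc1OCOC | intermediate (not isolated)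
19 | 2-[(Z)-4-[2-(methoxymethoxy)-4-(triisopropylsilyloxy)phenyl]-2-methylbut-1-enyl]-4,4,5,5-tetramethyl-1,3,2-dioxaborolane | C/C(CCc1ccc(O[Si](C(C)C)(C(C)C)C(C)C)cc1OCOC)=C/B1OC(C)(C)C(C)(C)O1 | intermediate
20 | (3R,4Z)-1-[2,4-bis(methoxymethoxy)-3-(3-methylbut-2-enyl)phenyl]-3-[3-bromo-2,6-bis(methoxymethoxy)phenyl]-7-[2-(methoxymethoxy)-4-(triisopropylsilyloxy)phenyl]-5-methylhept-4-en-1-one | O=C(c1ccc(OCOC)c(CC=C(C)C)c1OCOC)C[C@@H](c1c(OCOC)ccc(Br)c1OCOC)/C=C(/C)CCc1ccc(O[Si](C(C)C)(C(C)C)C(C)C)cc1OCOC | intermediate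
21 | (3R,4Z)-1-[2,4-bis(methoxymethoxy)-3-(3-methylbut-2-enyl)phenyl]-3-[3-bromo-2,6-bis(methoxymethoxy)phenyl]-7-[4-hydroxy-2-(methoxymethoxy)phenyl]-5-methylhept-4-en-1-one | O=C(c1ccc(OCOC)c(CC=C(C)C)c1OCOC)C[C@@H](c1c(OCOC)ccc(Br)c1OCOC)/C=C(/C)CCc1ccc(O)cc1OCOC | intermediate (key-step precursor)
22 | (3R,4Z)-1-[2,4-bis(methoxymethoxy)-3-(3-methylbut-2-enyl)phenyl]-3-[3-bromo-2,6-bis(methoxymethoxy)phenyl]-7-[2-(methoxymethoxy)-4-oxocyclohexa-2,5-dien-1-ylidene]-5-methylhept-4-en-1-one (methide geometry not defined) | O=C(c1ccc(OCOC)c(CC=C(C)C)c1OCOC)C[C@@H](c1c(OCOC)ccc(Br)c1OCOC)/C=C(/C)CC=C1C=CC(=O)C=C1OCOC | intermediate (not isolated)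
23 | [2,4-bis(methoxymethoxy)-3-(3-methylbut-2-enyl)phenyl][(1S,2S,6R)-2-[3-bromo-2,6-bis(methoxymethoxy)phenyl]-6-[4-hydroxy-2-(methoxymethoxy)phenyl]-4-methylcyclohex-3-en-1-yl]methanone | O=C(c1ccc(OCOC)c(CC=C(C)C)c1OCOC)[C@@H]2[C@@H](c3c(OCOC)ccc(Br)c3OCOC)C=C(C)C[C@H]2c2ccc(O)cc2OCOC | intermediate (key-step product)
24 | [(1S,2S,6R)-6-[2,4-bis(methoxymethoxy)phenyl]-2-[3-bromo-2,6-bis(methoxymethoxy)phenyl]-4-methylcyclohex-3-en-1-yl][2,4-bis(methoxymethoxy)-3-(3-methylbut-2-enyl)phenyl]methanone | O=C(c1ccc(OCOC)c(CC=C(C)C)c1OCOC)[C@@H]2[C@@H](c3c(OCOC)ccc(Br)c3OCOC)C=C(C)C[C@H]2c2ccc(OCOC)cc2OCOC | intermediate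
25 | [(1S,2S,6R)-6-[2,4-bis(methoxymethoxy)phenyl]-2-[3-(1-ethoxyethenyl)-2,6-bis(methoxymethoxy)phenyl]-4-methylcyclohex-3-en-1-yl][2,4-bis(methoxymethoxy)-3-(3-methylbut-2-enyl)phenyl]methanone | O=C(c1ccc(OCOC)c(CC=C(C)C)c1OCOC)[C@@H]2[C@@H](c3c(OCOC)ccc(C(=C)OCC)c3OCOC)C=C(C)C[C@H]2c2ccc(OCOC)cc2OCOC | intermediate (not isolated)
26 | [(1S,2S,6R)-2-[3-acetyl-2,6-bis(methoxymethoxy)phenyl]-6-[2,4-bis(methoxymethoxy)phenyl]-4-methylcyclohex-3-en-1-yl][2,4-bis(methoxymethoxy)-3-(3-methylbut-2-enyl)phenyl]methanone | O=C(c1ccc(OCOC)c(CC=C(C)C)c1OCOC)[C@@H]2[C@@H](c3c(OCOC)ccc(C(C)=O)c3OCOC)C=C(C)C[C@H]2c2ccc(OCOC)cc2OCOC | intermediate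
27 | 2,4-bis(methoxymethoxy)benzaldehyde | O=Cc1ccc(OCOC)cc1OCOC | intermediate
28 | (E)-1-[3-[(1S,5R,6S)-6-[2,4-bis(methoxymethoxy)-3-(3-methylbut-2-enyl)benzoyl]-5-[2,4-bis(methoxymethoxy)phenyl]-3-methylcyclohex-2-en-1-yl]-2,4-bis(methoxymethoxy)phenyl]-3-[2,4-bis(methoxymethoxy)phenyl]prop-2-en-1-one | O=C(c1ccc(OCOC)c(CC=C(C)C)c1OCOC)[C@@H]2[C@@H](c3c(OCOC)ccc(C(=O)/C=C/c4ccc(OCOC)cc4OCOC)c3OCOC)C=C(C)C[C@H]2c2ccc(OCOC)cc2OCOC | intermediate
29 | kuwanon I, (E)-1-[3-[(1S,5R,6S)-6-[2,4-dihydroxy-3-(3-methylbut-2-enyl)benzoyl]-5-(2,4-dihydroxyphenyl)-3-methylcyclohex-2-en-1-yl]-2,4-dihydroxyphenyl]-3-(2,4-dihydroxyphenyl)prop-2-en-1-one | CC(C)=CCc1c(O)ccc(C(=O)[C@@H]2[C@@H](c3c(O)ccc(C(=O)/C=C/c4ccc(O)cc4O)c3O)C=C(C)C[C@H]2c2ccc(O)cc2O)c1O | target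

Total step count: 20. Longest linear sequence: 13 steps (8 to 29 through steps 6, 7, 8, 9, 10, 12, 13, 14, 15, 16, 17, 19 and 20).

Steps most likely to fail

Step 15. The quinone methide may tautomerise to the aryl-conjugated diene or oligomerise faster than the slowly formed enol can capture it, or the product phenol may be oxidised further. The fallback builds the ring by the known enantioselective Diels–Alder reaction of a 2'-hydroxychalcone with an aryl diene; it sets out from 2, 6 and 27 and comes back to the route at 24. Selective alkylation of the non-chelated hydroxyl of 2 (MOMCl, K2CO3, acetone) should give 1-[2-hydroxy-4-(methoxymethoxy)-3-(3-methylbut-2-enyl)phenyl]ethanone F1, and Claisen–Schmidt condensation with 27 (KOH, EtOH) should give (E)-3-[2,4-bis(methoxymethoxy)phenyl]-1-[2-hydroxy-4-(methoxymethoxy)-3-(3-methylbut-2-enyl)phenyl]prop-2-en-1-one F2. Aldehyde 6 is condensed with acetone (NaOH, acetone/H2O) to (E)-4-[3-bromo-2,6-bis(methoxymethoxy)phenyl]but-3-en-2-one F3 and methylenated (Ph3PCH3Br, KOt-Bu, THF) to 1-bromo-2,4-bis(methoxymethoxy)-3-[(1E)-3-methylbuta-1,3-dienyl]benzene F4. Cycloaddition of F2 and F4 on a chiral borate (BH3·THF, AcOH, the appropriate enantiomer of VANOL, THF), in which boron binds the 2'-hydroxy ketone, should give, after separation from the endo isomer, the all-trans adduct [(1S,2S,6R)-6-[2,4-bis(methoxymethoxy)phenyl]-2-[3-bromo-2,6-bis(methoxymethoxy)phenyl]-4-methylcyclohex-3-en-1-yl][2-hydroxy-4-(methoxymethoxy)-3-(3-methylbut-2-enyl)phenyl]methanone F5. Capping its chelated phenol (MOMCl, NaH, DMF) gives 24.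

Step 13. Insertion into the beta carbon flanked by a 2,6-disubstituted aryl ring may be slow, so that protodeboronation of 19 takes over, or facial selectivity may be poor. The fallback is the metal-free, chiral-diol-catalysed conjugate alkenylation of enones; it sets out from 19 (with 7) and comes back at 20. Oxidative cleavage of the pinacol ester (NaIO4, NH4OAc, acetone/H2O) should give [(Z)-4-[2-(methoxymethoxy)-4-(triisopropylsilyloxy)phenyl]-2-methylbut-1-enyl]boronic acid F6. F6 is then added to 7 with 3,3'-bis(pentafluorophenyl)-BINOL (20 mol %, enantiomer chosen for Si-face delivery), Mg(Ot-Bu)2 (10 mol %), toluene, 4 Å molecular sieves, 70 °C, where the chiral boronate ester delivers the alkenyl group to the s-cis enone.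

Step 20. Acid may close the prenyl group onto its neighbouring phenol (chroman), cyclise the 2'-hydroxychalcone to a flavanone, or cleave the eight acetals incompletely. The fallback replaces protic hydrolysis by non-protic transprotection; it sets out from 28 and comes back at 29. TESOTf and 2,2'-bipyridyl (CH2Cl2, 0 °C) should convert the aryl MOM ethers into the octakis(triethylsilyl) ether of kuwanon I F7, and buffered fluoride (TBAF, AcOH, THF, 0 °C) then frees the phenols.

Further compounds
F1 | step 15 | 1-[2-hydroxy-4-(methoxymethoxy)-3-(3-methylbut-2-enyl)phenyl]ethanone | CC(=O)c1ccc(OCOC)c(CC=C(C)C)c1O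
F2 | step 15 | (E)-3-[2,4-bis(methoxymethoxy)phenyl]-1-[2-hydroxy-4-(methoxymethoxy)-3-(3-methylbut-2-enyl)phenyl]prop-2-en-1-one | O=C(/C=C/c1ccc(OCOC)cc1OCOC)c1ccc(OCOC)c(CC=C(C)C)c1O
F3 | step 15 | (E)-4-[3-bromo-2,6-bis(methoxymethoxy)phenyl]but-3-en-2-one | CC(=O)/C=C/c1c(OCOC)ccc(Br)c1OCOC
F4 | step 15 | 1-bromo-2,4-bis(methoxymethoxy)-3-[(1E)-3-methylbuta-1,3-dienyl]benzene | C=C(C)/C=C/c1c(OCOC)ccc(Br)c1OCOC
F5 | step 15 | [(1S,2S,6R)-6-[2,4-bis(methoxymethoxy)phenyl]-2-[3-bromo-2,6-bis(methoxymethoxy)phenyl]-4-methylcyclohex-3-en-1-yl][2-hydroxy-4-(methoxymethoxy)-3-(3-methylbut-2-enyl)phenyl]methanone | O=C(c1ccc(OCOC)c(CC=C(C)C)c1O)[C@@H]2[C@@H](c3c(OCOC)ccc(Br)c3OCOC)C=C(C)C[C@H]2c2ccc(OCOC)cc2OCOC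
F6 | step 13 | [(Z)-4-[2-(methoxymethoxy)-4-(triisopropylsilyloxy)phenyl]-2-methylbut-1-enyl]boronic acid | C/C(CCc1ccc(O[Si](C(C)C)(C(C)C)C(C)C)cc1OCOC)=C/B(O)O
F7 | step 20 | octakis(triethylsilyl) ether of kuwanon I | O=C(c1ccc(O[Si](CC)(CC)CC)c(CC=C(C)C)c1O[Si](CC)(CC)CC)[C@@H]2[C@@H](c3c(O[Si](CC)(CC)CC)ccc(C(=O)/C=C/c4ccc(O[Si](CC)(CC)CC)cc4O[Si](CC)(CC)CC)c3O[Si](CC)(CC)CC)C=C(C)C[C@H]2c2ccc(O[Si](CC)(CC)CC)cc2O[Si](CC)(CC)CC
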